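**Retrosynthetic overview**
1. The strategy rests on ring C (third ring from the 2,4,6-trihydroxyphenyl end). It carries O–ring B at C1, OH at C3 and C5, and O–ring D at C4. This is a six-carbon triketide in which the C1 carbonyl is held as an aryl enol ether and C4 bears an aryloxy group.
2. Key disconnection: the C2–C3 bond of ring C, made by Claisen cyclisation of an open-chain methyl 2-aryloxy-3-oxo-5-aryloxyhex-4-enoate (methyl group becomes C2, ester carbon becomes C3). Ring C is the only ring formed; rings A, B and D–G are bought as arenes.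
3. Both ether bonds of ring C are made on non-aromatic carbon: SN2 of the DEFG phenol on methyl bromoacetate (C–O–D) and oxa-Michael addition of the AB phenol to but-2-ynal (B–O–C). The halves are joined by aldol addition and oxidation, so the alkyne never coexists with an acidic beta-keto ester.
4. AB phenol: Ullmann coupling, then hydrogenolysis. DEFG phenol: one Chan–Lam coupling, then two Ullmann/Dakin cycles in which an aryl aldehyde serves as a masked phenol.
5. Global O-demethylation is the last step.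

Key step: step 13

Remark: the target has no stereocentre and its diaryl ether axes rotate freely, so it is achiral and no step has to set configuration; but-2-ynal is taken as a purchased reagent.

Abbreviations used in names: ArAB = 2,6-dimethoxy-4-(2,4,6-trimethoxyphenoxy)phenyl; ArDEFG = 2-{4-[3,5-dimethoxy-4-(3,4,5-trimethoxyphenoxy)phenoxy]-3,5-dimethoxyphenoxy}-3,4,5-trimethoxyphenyl. Rings are lettered A (2,4,6-trioxygenated end) to G (3,4,5-trioxygenated end).

**Route**

Step 1
Reactants: 1 4-bromo-2,6-dimethoxyphenol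
Product: 2 2-(benzyloxy)-5-bromo-1,3-dimethoxybenzene
Conditions: BnBr, K2CO3, DMF, rt
Reagents that add atoms: benzyl bromide, BrCc1ccccc1
Why: Williamson O-benzylation of the phenol masks the ring-B oxygen that must later be the free nucleophile, with a group removable in the presence of methyl ethers.

Step 2
Reactants: 2 2-(benzyloxy)-5-bromo-1,3-dimethoxybenzene; 3 2,4,6-trimethoxyphenol
Product: 4 2-(benzyloxy)-1,3-dimethoxy-5-(2,4,6-trimethoxyphenoxy)benzene
Conditions: CuI (10 mol%), picolinic acid (20 mol%), K3PO4, DMSO, 90 °C, Ar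
Reagents that add atoms: none
Why: Ullmann diaryl ether coupling under Cu(I)/picolinic acid accepts di-ortho-substituted phenols when the aryl bromide is unhindered, which is the pairing chosen here for the A–O–B bond.

Step 3
Reactants: 4 2-(benzyloxy)-1,3-dimethoxy-5-(2,4,6-trimethoxyphenoxy)benzene
Product: 5 2,6-dimethoxy-4-(2,4,6-trimethoxyphenoxy)phenol (AB phenol)
Conditions: H2 (1 atm), 10% Pd/C, EtOAc–MeOH, rt
Reagents that add atoms: none
Why: Hydrogenolysis cleaves only the benzyl ether, since aryl methyl ethers and the diaryl ether are inert to Pd/H2.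

Step 4
Reactants: 5 AB phenol; 6 but-2-ynal
Product: 7 (2E)-3-(ArAB-oxy)but-2-enal
Conditions: DABCO (20 mol%), CH2Cl2, 0 °C to rt
Reagents that add atoms: none
Why: Amine-catalysed oxa-Michael addition of a phenol to an ynal places the aryloxy group on the beta-carbon (the one bearing the methyl group), and reversible catalyst addition should favour the E isomer with aryloxy trans to CHO; any Z isomer is carried on because the geometry is erased in step 13.

Step 5
Reactants: 8 3,4,5-trimethoxyphenylboronic acid; 1 4-bromo-2,6-dimethoxyphenol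
Product: 9 5-bromo-1,3-dimethoxy-2-(3,4,5-trimethoxyphenoxy)benzene (FG bromide)
Conditions: Cu(OAc)2 (1 equiv, turned over by O2), pyridine, 4 Å MS, CH2Cl2, dry air, rt; boronic acid 2 equiv
Reagents that add atoms: none
Why: Chan–Lam–Evans O-arylation runs at room temperature, tolerates di-ortho-substituted phenols and leaves the aryl bromide untouched, so the bifunctional bromophenol reacts only through oxygen.

Step 6
Reactants: 9 FG bromide; 10 syringaldehyde (4-hydroxy-3,5-dimethoxybenzaldehyde)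
Product: 11 4-[3,5-dimethoxy-4-(3,4,5-trimethoxyphenoxy)phenoxy]-3,5-dimethoxybenzaldehyde
Conditions: CuI (10 mol%), picolinic acid (20 mol%), K3PO4, DMSO, 100 °C, Ar; aldehyde 1.5 equiv
Reagents that add atoms: none
Why: Ullmann coupling of a hindered phenol with an unhindered aryl bromide as in step 2; the non-enolisable aldehyde survives and serves as the masked ring-E phenol.

Step 7
Reactants: 11 the EFG aldehyde
Product: 13 4-[3,5-dimethoxy-4-(3,4,5-trimethoxyphenoxy)phenoxy]-3,5-dimethoxyphenol (EFG phenol), via aryl formate 12 (not isolated)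
Conditions: mCPBA, CH2Cl2, 0 °C to rt; then K2CO3 (cat.), MeOH, rt
Reagents that add atoms: mCPBA, OOC(=O)c1cccc(Cl)c1
Why: Baeyer–Villiger (Dakin-type) oxidation of an electron-rich benzaldehyde, in which the trioxygenated aryl group migrates in preference to hydride, followed by methanolysis of the formate.

Step 8
Reactants: 13 EFG phenol; 14 2-bromo-3,4,5-trimethoxybenzaldehyde
Product: 15 2-(4-[3,5-dimethoxy-4-(3,4,5-trimethoxyphenoxy)phenoxy]-3,5-dimethoxyphenoxy)-3,4,5-trimethoxybenzaldehyde (DEFG aldehyde)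
Conditions: CuI (20 mol%), N,N-dimethylglycine·HCl (40 mol%), Cs2CO3, dioxane, 100 °C, Ar
Reagents that add atoms: none
Why: Ullmann coupling of an unhindered, electron-rich phenol with an ortho-formyl aryl bromide, where the ortho carbonyl activates the C–Br bond as in the classical couplings of 2-bromo-3,4,5-trialkoxybenzoyl compounds used for gallate-derived diaryl ethers.

Step 9
Reactants: 15 DEFG aldehyde
Product: 17 ArDEFG–OH (DEFG phenol), via aryl formate 16 (not isolated)
Conditions: mCPBA, CH2Cl2, 0 °C to rt; then K2CO3 (cat.), MeOH, rt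
Reagents that add atoms: mCPBA, OOC(=O)c1cccc(Cl)c1
Why: Baeyer–Villiger/Dakin sequence as in step 7; aryl migration is favoured by the ortho-aryloxy and para-methoxy groups, and the new OH sits on ring D next to the O–E ether.

Step 10
Reactants: 17 DEFG phenol; 18 methyl bromoacetate
Product: 19 methyl 2-(ArDEFG-oxy)acetate
Conditions: K2CO3, acetone, 50 °C
Reagents that add atoms: none
Why: Williamson SN2 alkylation forms the C–O–D ether on an sp3 carbon and brings in the two carbons that become C3 and C4 of ring C.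

Step 11
Reactants: 19 methyl 2-(ArDEFG-oxy)acetate; 7 (2E)-3-(ArAB-oxy)but-2-enal
Product: 20 methyl (4E)-2-(ArDEFG-oxy)-3-hydroxy-5-(ArAB-oxy)hex-4-enoate (racemic mixture of diastereomers)
Conditions: LDA (1.1 equiv, commercial solution), THF, −78 °C; then 7, −78 °C; sat. aq. NH4Cl at −78 °C
Reagents that add atoms: none
Why: Aldol addition of a lithium glycolate-ester enolate to an enal goes 1,2 at −78 °C and needs one equivalent of base; the two new stereocentres are not controlled because both are destroyed in steps 12 and 13.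

Step 12
Reactants: 20 the aldol adduct
Product: 21 methyl (4E)-2-(ArDEFG-oxy)-3-oxo-5-(ArAB-oxy)hex-4-enoate (racemic at C2; cyclisation precursor)
Conditions: Dess–Martin periodinane (1.2 equiv), pyridine, CH2Cl2, 0 °C to rt; Et3N-deactivated silica
Reagents that add atoms: none
Why: Dess–Martin oxidation of the secondary allylic alcohol under pyridine buffer gives the beta-keto ester without acid that would hydrolyse the aryl enol ether.

Step 13
Reactants: 21 the cyclisation precursor
Product: 23 2-(ArDEFG-oxy)-5-(ArAB-oxy)benzene-1,3-diol (heptamer with free 3,5-dihydroxy ring C), via cyclohexenedione tautomer 22 (not isolated)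
Conditions: LDA (4 equiv), THF–DMPU, −78 °C (21 added to the base), then to rt; sat. aq. NH4Cl
Reagents that add atoms: none
Why: LDA removes first the doubly activated C2–H and then a proton of the C6 methyl group, and the terminal carbon of the resulting cross-conjugated dianion attacks the ester carbonyl; loss of methoxide gives 22 as its enolate, which enolises to the aromatic ring-C bis-phenoxide. The closest known reaction type is the biomimetic Claisen (Dieckmann-type) cyclisation of 3,5-dioxo ester polyanions and of gamma-deprotonated beta-alkoxy enones to phloroglucinol derivatives. Ring C closes in a vinylogous 6-(enolendo)-exo-trig mode, the whole dienolate lying inside the new ring, and the bond formed is C2–C3 of ring C. No stereocentre is formed, and the C2 centre and the enol ether geometry of 21 are erased because the former C4–C5 double bond becomes a rotatable single bond in the dienolate. The step needs C-acylation at C6 to win over attack of the ester-enolate oxygen on C5 (addition–elimination that would expel the AB aryloxide and give a 2-methoxy-4-pyranone) and over external displacement of that aryloxide. Inverse addition to excess non-nucleophilic amide at −78 °C should convert the monoanion at once into the dianion, in which C5 is no longer electrophilic, while the aryl cap on the ring-C C1 oxygen excludes 2-pyranone formation and DMPU loosens the lithium chelate so the ester can rotate cis to C4.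

Step 14
Reactants: 23 the ring-C diol heptamer
Product: 24 target CNP0304148.0 (heptadecahydroxy heptamer)
Conditions: BBr3 (1 M in CH2Cl2, large excess), CH2Cl2, −78 °C to rt; degassed ice-water; Sephadex LH-20 under Ar
Reagents that add atoms: none
Why: Boron tribromide cleavage of aryl methyl ethers removes all fifteen O-methyl groups by bromide attack on the methyl carbon, while diaryl ether bonds have no such pathway and should stay intact.

**Compound list**
1 | 4-bromo-2,6-dimethoxyphenol | COc1cc(Br)cc(OC)c1O | starting material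
2 | 2-(benzyloxy)-5-bromo-1,3-dimethoxybenzene | COc1cc(Br)cc(OC)c1OCc1ccccc1 | intermediate
3 | 2,4,6-trimethoxyphenol | COc1cc(OC)c(O)c(OC)c1 | starting material
4 | 2-(benzyloxy)-1,3-dimethoxy-5-(2,4,6-trimethoxyphenoxy)benzene | COc1cc(OC)c(Oc2cc(OC)c(OCc3ccccc3)c(OC)c2)c(OC)c1 | intermediate
5 | 2,6-dimethoxy-4-(2,4,6-trimethoxyphenoxy)phenol (AB phenol) | COc1cc(OC)c(Oc2cc(OC)c(O)c(OC)c2)c(OC)c1 | intermediate
6 | but-2-ynal | CC#CC=O | starting material
7 | (2E)-3-(ArAB-oxy)but-2-enal | C/C(Oc1c(OC)cc(Oc2c(OC)cc(OC)cc2OC)cc1OC)=C\C=O | intermediate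
8 | 3,4,5-trimethoxyphenylboronic acid | COc1cc(B(O)O)cc(OC)c1OC | starting material
9 | 5-bromo-1,3-dimethoxy-2-(3,4,5-trimethoxyphenoxy)benzene (FG bromide) | COc1cc(Br)cc(OC)c1Oc1cc(OC)c(OC)c(OC)c1 | intermediate
10 | syringaldehyde | COc1cc(C=O)cc(OC)c1O | starting material
11 | 4-[3,5-dimethoxy-4-(3,4,5-trimethoxyphenoxy)phenoxy]-3,5-dimethoxybenzaldehyde | COc1cc(C=O)cc(OC)c1Oc1cc(OC)c(Oc2cc(OC)c(OC)c(OC)c2)c(OC)c1 | intermediate
12 | 4-[3,5-dimethoxy-4-(3,4,5-trimethoxyphenoxy)phenoxy]-3,5-dimethoxyphenyl formate | COc1cc(OC=O)cc(OC)c1Oc1cc(OC)c(Oc2cc(OC)c(OC)c(OC)c2)c(OC)c1 | intermediate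
13 | 4-[3,5-dimethoxy-4-(3,4,5-trimethoxyphenoxy)phenoxy]-3,5-dimethoxyphenol (EFG phenol) | COc1cc(O)cc(OC)c1Oc1cc(OC)c(Oc2cc(OC)c(OC)c(OC)c2)c(OC)c1 | intermediate
14 | 2-bromo-3,4,5-trimethoxybenzaldehyde | COc1cc(C=O)c(Br)c(OC)c1OC | starting material
15 | DEFG aldehyde (ArDEFG with CHO in place of the free valence) | COc1cc(C=O)c(Oc2cc(OC)c(Oc3cc(OC)c(Oc4cc(OC)c(OC)c(OC)c4)c(OC)c3)c(OC)c2)c(OC)c1OC | intermediate
16 | ArDEFG formate | COc1cc(OC=O)c(Oc2cc(OC)c(Oc3cc(OC)c(Oc4cc(OC)c(OC)c(OC)c4)c(OC)c3)c(OC)c2)c(OC)c1OC | intermediate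
17 | ArDEFG–OH (DEFG phenol) | COc1cc(O)c(Oc2cc(OC)c(Oc3cc(OC)c(Oc4cc(OC)c(OC)c(OC)c4)c(OC)c3)c(OC)c2)c(OC)c1OC | intermediate
18 | methyl bromoacetate | COC(=O)CBr | starting material
19 | methyl 2-(ArDEFG-oxy)acetate | COC(=O)COc1cc(OC)c(OC)c(OC)c1Oc1cc(OC)c(Oc2cc(OC)c(Oc3cc(OC)c(OC)c(OC)c3)c(OC)c2)c(OC)c1 | intermediate
20 | methyl (4E)-2-(ArDEFG-oxy)-3-hydroxy-5-(ArAB-oxy)hex-4-enoate (diastereomer mixture, racemic) | C/C(Oc1c(OC)cc(Oc2c(OC)cc(OC)cc2OC)cc1OC)=C\C(O)C(Oc1cc(OC)c(OC)c(OC)c1Oc1cc(OC)c(Oc2cc(OC)c(Oc3cc(OC)c(OC)c(OC)c3)c(OC)c2)c(OC)c1)C(=O)OC | intermediate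
21 | methyl (4E)-2-(ArDEFG-oxy)-3-oxo-5-(ArAB-oxy)hex-4-enoate (racemic) | C/C(Oc1c(OC)cc(Oc2c(OC)cc(OC)cc2OC)cc1OC)=C\C(=O)C(Oc1cc(OC)c(OC)c(OC)c1Oc1cc(OC)c(Oc2cc(OC)c(Oc3cc(OC)c(OC)c(OC)c3)c(OC)c2)c(OC)c1)C(=O)OC | intermediate
22 | 2-(ArDEFG-oxy)-5-(ArAB-oxy)cyclohex-4-ene-1,3-dione | O=C1CC(Oc2c(OC)cc(Oc3c(OC)cc(OC)cc3OC)cc2OC)=CC(=O)C1Oc1cc(OC)c(OC)c(OC)c1Oc1cc(OC)c(Oc2cc(OC)c(Oc3cc(OC)c(OC)c(OC)c3)c(OC)c2)c(OC)c1 | intermediate
23 | 2-(ArDEFG-oxy)-5-(ArAB-oxy)benzene-1,3-diol | COc1cc(OC)c(Oc2cc(OC)c(Oc3cc(O)c(Oc4cc(OC)c(OC)c(OC)c4Oc4cc(OC)c(Oc5cc(OC)c(Oc6cc(OC)c(OC)c(OC)c6)c(OC)c5)c(OC)c4)c(O)c3)c(OC)c2)c(OC)c1 | intermediate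
24 | CNP0304148.0 | Oc1cc(O)c(Oc2cc(O)c(Oc3cc(O)c(Oc4cc(O)c(O)c(O)c4Oc4cc(O)c(Oc5cc(O)c(Oc6cc(O)c(O)c(O)c6)c(O)c5)c(O)c4)c(O)c3)c(O)c2)c(O)c1 | target

**Step count**
Total steps: 14. Longest linear sequence: 10 (steps 5 to 14).

**Steps most likely to fail**

Step 13. The monoanion may close through the ester-enolate oxygen or lose the AB aryloxide before the second deprotonation, or the dianion may fail to attack the enolate-deactivated ester. The fallback builds ring C from a bought arene and sets out from 17. SNAr of 17 on 2-fluoro-1,3-dimethoxy-5-nitrobenzene (K2CO3, DMSO, 90 °C; para-nitro activation) should give the nitro pentamer 1-(ArDEFG-oxy)-2,6-dimethoxy-4-nitrobenzene F1. Hydrogenation (H2, Pd/C) gives the aniline 4-(ArDEFG-oxy)-3,5-dimethoxyaniline F2. Diazotisation–iodination (NaNO2, p-TsOH, KI, MeCN–H2O) gives the aryl iodide 2-(ArDEFG-oxy)-5-iodo-1,3-dimethoxybenzene F3. Ullmann coupling of F3 with 5 under the conditions of step 2 gives the permethylated heptamer F4, and BBr3 demethylation of F4 returns to the route at 24.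

Step 8. Oxidative addition at the doubly ortho-substituted bromide may be slow, with hydrodebromination and aldehyde degradation competing. The fallback reverses the polarity of the D–O–E coupling (hindered phenol plus unhindered bromide) and sets out from 9, bypassing steps 6 to 9. Lithium–bromine exchange and borylation (n-BuLi, THF, −78 °C; B(OiPr)3; aq. HCl) gives [3,5-dimethoxy-4-(3,4,5-trimethoxyphenoxy)phenyl]boronic acid F5. Chan–Lam coupling of F5 with 1 as in step 5 gives the EFG bromide 5-bromo-2-[3,5-dimethoxy-4-(3,4,5-trimethoxyphenoxy)phenoxy]-1,3-dimethoxybenzene F6. Separately, 3,4,5-trimethoxyphenol is protected (MOMCl, iPr2NEt) as 1,2,3-trimethoxy-5-(methoxymethoxy)benzene F7. Directed ortho-lithiation at its only type of ring C–H (n-BuLi, THF, 0 °C), then B(OMe)3 and H2O2/NaOH, gives 2,3,4-trimethoxy-6-(methoxymethoxy)phenol F8. Ullmann coupling of F6 with F8 (CuI, picolinic acid, K3PO4, DMSO) gives the MOM ether of the DEFG phenol F9, and HCl in MeOH removes the MOM group to return at 17.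

Step 14. Ether cleavage may stay incomplete at some of the fifteen sites, and the pyrogallol- and phloroglucinol-type rings may oxidise during isolation of the free polyphenol. The fallback isolates through a stable derivative and sets out from 23. After BBr3 treatment as before, the crude product is not purified but acetylated at once (Ac2O, pyridine, DMAP) to the heptadecaacetate F10. F10 can be chromatographed on silica, and under-demethylated material can be separated and resubmitted. Acid-catalysed methanolysis (HCl from AcCl in degassed MeOH, rt, Ar) then releases 24 with only volatile by-products.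

**Further compounds**
F1 | step 13 | 1-(ArDEFG-oxy)-2,6-dimethoxy-4-nitrobenzene | COc1cc([N+](=O)[O-])cc(OC)c1Oc1cc(OC)c(OC)c(OC)c1Oc1cc(OC)c(Oc2cc(OC)c(Oc3cc(OC)c(OC)c(OC)c3)c(OC)c2)c(OC)c1
F2 | step 13 | 4-(ArDEFG-oxy)-3,5-dimethoxyaniline | COc1cc(N)cc(OC)c1Oc1cc(OC)c(OC)c(OC)c1Oc1cc(OC)c(Oc2cc(OC)c(Oc3cc(OC)c(OC)c(OC)c3)c(OC)c2)c(OC)c1
F3 | step 13 | 2-(ArDEFG-oxy)-5-iodo-1,3-dimethoxybenzene | COc1cc(I)cc(OC)c1Oc1cc(OC)c(OC)c(OC)c1Oc1cc(OC)c(Oc2cc(OC)c(Oc3cc(OC)c(OC)c(OC)c3)c(OC)c2)c(OC)c1
F4 | step 13 | permethylated heptamer (ring C as 3,5-dimethoxy) | COc1cc(OC)c(Oc2cc(OC)c(Oc3cc(OC)c(Oc4cc(OC)c(OC)c(OC)c4Oc4cc(OC)c(Oc5cc(OC)c(Oc6cc(OC)c(OC)c(OC)c6)c(OC)c5)c(OC)c4)c(OC)c3)c(OC)c2)c(OC)c1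
F5 | step 8 | [3,5-dimethoxy-4-(3,4,5-trimethoxyphenoxy)phenyl]boronic acid | COc1cc(B(O)O)cc(OC)c1Oc1cc(OC)c(OC)c(OC)c1
F6 | step 8 | 5-bromo-2-[3,5-dimethoxy-4-(3,4,5-trimethoxyphenoxy)phenoxy]-1,3-dimethoxybenzene | COc1cc(Br)cc(OC)c1Oc1cc(OC)c(Oc2cc(OC)c(OC)c(OC)c2)c(OC)c1
F7 | step 8 | 1,2,3-trimethoxy-5-(methoxymethoxy)benzene | COCOc1cc(OC)c(OC)c(OC)c1
F8 | step 8 | 2,3,4-trimethoxy-6-(methoxymethoxy)phenol | COCOc1cc(OC)c(OC)c(OC)c1O
F9 | step 8 | methoxymethyl ether of the DEFG phenol | COCOc1cc(OC)c(OC)c(OC)c1Oc1cc(OC)c(Oc2cc(OC)c(Oc3cc(OC)c(OC)c(OC)c3)c(OC)c2)c(OC)c1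
F10 | step 14 | heptadecaacetate of the target | CC(=O)Oc1cc(OC(C)=O)c(Oc2cc(OC(C)=O)c(Oc3cc(OC(C)=O)c(Oc4cc(OC(C)=O)c(OC(C)=O)c(OC(C)=O)c4Oc4cc(OC(C)=O)c(Oc5cc(OC(C)=O)c(Oc6cc(OC(C)=O)c(OC(C)=O)c(OC(C)=O)c6)c(OC(C)=O)c5)c(OC(C)=O)c4)c(OC(C)=O)c3)c(OC(C)=O)c2)c(OC(C)=O)c1
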